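**Retrosynthetic overview**
1. The C2 hydroxyl is unmasked last from a methoxy group: the target goes back to 3-[(2R)-2-acetoxypentadecyl]-2,5-dimethoxy-1,4-benzoquinone, in which only the C2 methoxy group is flanked by the side chain.
2. Key disconnection: the bond from the side-chain CH2 (C1') to quinone C3, made by silver-catalysed oxidative decarboxylation of (3R)-3-acetoxyhexadecanoic acid and addition of the primary radical to a ring C–H of 2,5-dimethoxy-1,4-benzoquinone; the complete side chain, with stereocentre and acetate, meets the ring at its final oxidation level.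
3. Enabling feature: C1' is a CH2 directly beside the acetoxy carbinol carbon, so a carboxyl group can stand where the ring will be; C3 and C6 of the quinone ring are the C–H ends of its two enone C=C bonds, which take up an alkyl radical and return to the quinone on oxidation, and the twofold symmetry of the dimethoxyquinone makes them one and the same position.
4. The stereocentre comes from Noyori hydrogenation of tert-butyl 3-oxohexadecanoate (tetradecanoyl chloride plus Meldrum's acid); the acetate is put on before the coupling and is never removed.
5. Ring formation: none; the only ring, the quinone, is bought intact.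

Key step: step 5

Remark: the carbinol carbon of the target is (R) (OAc > CH2–quinone > CH2–alkyl > H). A CH2CO2R group takes the same rank as CH2–quinone, so every isolated precursor from the hydrogenation product onward carries the same descriptor and the same spatial arrangement.

**Step 1**
Reactants: 1 tetradecanoyl chloride; 2 Meldrum's acid (2,2-dimethyl-1,3-dioxane-4,6-dione)
Product: 5 tert-butyl 3-oxohexadecanoate, via 5-(1-hydroxytetradecylidene) Meldrum's acid 3 (not isolated), via tetradecanoylketene 4 (not isolated)
Conditions: pyridine (2 equiv), CH2Cl2, 0 °C to rt; 1 M HCl wash, evaporation; then t-BuOH, toluene, 90 °C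
Reagents that add atoms: tert-butanol, CC(C)(C)O
Why: C-acylation of Meldrum's acid gives 3, which on heating loses acetone and CO2 to the acylketene 4 that the alcohol traps, the standard Meldrum's acid route to β-keto esters.

**Step 2**
Reactants: 5 tert-butyl 3-oxohexadecanoate
Product: 6 tert-butyl (3R)-3-hydroxyhexadecanoate
Conditions: H2 (50 bar), RuCl2[(R)-BINAP] (0.5 mol %), MeOH, 50 °C
Reagents that add atoms: none
Why: Noyori asymmetric hydrogenation of a β-keto ester, in which the ester carbonyl chelates ruthenium and the (R)-BINAP ligand directs hydride to one face of the ketone, should set the (R) carbinol centre as is usual for 3-oxoalkanoates.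

**Step 3**
Reactants: 6 tert-butyl (3R)-3-hydroxyhexadecanoate
Product: 7 tert-butyl (3R)-3-acetoxyhexadecanoate
Conditions: Ac2O, DMAP (cat.), pyridine, rt
Reagents that add atoms: acetic anhydride, CC(=O)OC(C)=O
Why: DMAP-catalysed acylation of a secondary alcohol is reliable and does not touch the stereocentre, and β-elimination is not expected at room temperature.

**Step 4**
Reactants: 7 tert-butyl (3R)-3-acetoxyhexadecanoate
Product: 8 (3R)-3-acetoxyhexadecanoic acid
Conditions: TFA/CH2Cl2 (1:3), rt
Reagents that add atoms: none
Why: Acid-mediated cleavage of a tert-butyl ester with loss of 2-methylpropene frees the acid without base, so the β-acetoxy group should be neither hydrolysed nor eliminated.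

**Step 5**
Reactants: 8 (3R)-3-acetoxyhexadecanoic acid; 9 2,5-dimethoxy-1,4-benzoquinone
Product: 12 3-[(2R)-2-acetoxypentadecyl]-2,5-dimethoxy-1,4-benzoquinone, via 2-acetoxypentadecyl radical 10 (not isolated), via ring adduct radical 11 (not isolated)
Conditions: AgNO3 (0.3 equiv), (NH4)2S2O8 (1.5 equiv, slow addition), 9 (3 equiv), MeCN/H2O (2:1), 65 °C
Reagents that add atoms: none
Why: Persulfate oxidises monovalent silver to divalent silver, which oxidises the carboxylate of 8 with loss of CO2 to the primary radical 10; 10 adds to the unsubstituted ring carbon C3 of 9 to give the adduct radical 11, stabilised by the C2 methoxy oxygen and the C1 carbonyl, and 11 is oxidised and deprotonated back to the quinone 12. The closest known reaction type is the silver-catalysed persulfate decarboxylative C–H alkylation of quinones (a Minisci-type radical alkylation with Kochi–Anderson radical generation), which is established for alkoxy-substituted quinones. No ring is closed and no stereocentre is made; the acetoxy carbon is β to the radical centre, never becomes trigonal and keeps its configuration. The regioselectivity that the step needs is secured by the twofold symmetry of 9, which makes C3 and C6 equivalent so that only one mono-alkyl quinone can form, while excess 9 and slow addition of the oxidant hold back a second alkylation at C6. The 1,2-acetoxy shift of a β-acetoxyalkyl radical (Surzur–Tanner rearrangement) is much slower than addition of a primary radical to a quinone, so the chain should arrive unrearranged.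

**Step 6**
Reactants: 12 3-[(2R)-2-acetoxypentadecyl]-2,5-dimethoxy-1,4-benzoquinone
Product: 13 3-[(2R)-2-acetoxypentadecyl]-2-hydroxy-5-methoxy-1,4-benzoquinone (target)
Conditions: 70% aq. HClO4, CH2Cl2, 0 °C to rt, stopped at full conversion
Reagents that add atoms: water, O
Why: Acid-catalysed addition–elimination hydrolysis of a vinylogous ester, in which the C2 methoxy group, twisted out of conjugation between the C1 carbonyl and the C3 side chain, is the one known to be cleaved selectively in 3-alkyl-2,5-dimethoxy-1,4-benzoquinones, while the coplanar C5 methoxy group and, in a short cold treatment, the acetate should remain.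

**Compound list**
1 | tetradecanoyl chloride | CCCCCCCCCCCCCC(=O)Cl | starting material
2 | Meldrum's acid (2,2-dimethyl-1,3-dioxane-4,6-dione) | CC1(C)OC(=O)CC(=O)O1 | starting material
3 | 5-(1-hydroxytetradecylidene)-2,2-dimethyl-1,3-dioxane-4,6-dione (acyl Meldrum's acid, enol form) | CCCCCCCCCCCCCC(O)=C1C(=O)OC(C)(C)OC1=O | intermediate
4 | tetradecanoylketene | CCCCCCCCCCCCCC(=O)C=C=O | intermediate
5 | tert-butyl 3-oxohexadecanoate | CCCCCCCCCCCCCC(=O)CC(=O)OC(C)(C)C | intermediate
6 | tert-butyl (3R)-3-hydroxyhexadecanoate | CCCCCCCCCCCCC[C@H](CC(=O)OC(C)(C)C)O | intermediate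
7 | tert-butyl (3R)-3-acetoxyhexadecanoate | CCCCCCCCCCCCC[C@H](CC(=O)OC(C)(C)C)OC(C)=O | intermediate
8 | (3R)-3-acetoxyhexadecanoic acid | CCCCCCCCCCCCC[C@H](CC(=O)O)OC(C)=O | intermediate
9 | 2,5-dimethoxy-1,4-benzoquinone | COC1=CC(=O)C(OC)=CC1=O | starting material
10 | 2-acetoxypentadecyl radical from 8 (primary radical at C1, acetoxy carbon configured as in 8) | CCCCCCCCCCCCC[C@H]([CH2])OC(C)=O | intermediate
11 | adduct radical of 10 at C3 of 9 (ring C3 now sp3, its configuration undefined and lost on re-oxidation; radical centre at C2) | CCCCCCCCCCCCC[C@H](CC1[C](OC)C(=O)C=C(OC)C1=O)OC(C)=O | intermediate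
12 | 3-[(2R)-2-acetoxypentadecyl]-2,5-dimethoxy-1,4-benzoquinone | CCCCCCCCCCCCC[C@H](CC1=C(OC)C(=O)C=C(OC)C1=O)OC(C)=O | intermediate
13 | 3-[(2R)-2-acetoxypentadecyl]-2-hydroxy-5-methoxy-1,4-benzoquinone, i.e. (2R)-1-(2-hydroxy-5-methoxy-3,6-dioxocyclohexa-1,4-dien-1-yl)pentadecan-2-yl acetate | CCCCCCCCCCCCC[C@H](CC1=C(O)C(=O)C=C(OC)C1=O)OC(C)=O | target

**Step count and risks**
Total step count: 6. Longest linear sequence: 6 steps (steps 1 to 6; 9 is bought).

Three steps most likely to fail:

Step 5 (key step). What may go wrong: radical capture by the electron-rich and sparingly soluble quinone is slow, so the radical is lost to hydrogen abstraction or dimerisation, or a second alkylation at C6 takes over. Fallback: the same bond is made by polar chemistry at the arene oxidation level. It sets out from 9, which is reduced (Na2S2O4, EtOAc/H2O) to 2,5-dimethoxybenzene-1,4-diol F1 and methylated (Me2SO4, K2CO3, acetone) to 1,2,4,5-tetramethoxybenzene F2; n-BuLi in THF at 0 °C then gives (2,3,5,6-tetramethoxyphenyl)lithium F3. In parallel, (R)-epichlorohydrin is opened with C12H25MgBr and CuI (cat.) to (2R)-1-chloropentadecan-2-ol F4 and closed with NaOH to (2R)-2-tridecyloxirane F5. F3 and F5 with BF3·OEt2 in THF at −78 °C should give (2R)-1-(2,3,5,6-tetramethoxyphenyl)pentadecan-2-ol F6 by attack at the terminal epoxide carbon. Ac2O/pyridine then gives (2R)-1-(2,3,5,6-tetramethoxyphenyl)pentadecan-2-yl acetate F7, and oxidative demethylation with (NH4)2Ce(NO3)6 in MeCN/H2O at 0 °C comes back to the route at 12.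

Step 6. What may go wrong: acid hydrolysis of the acetate during the demethylation, after which the freed hydroxyl closes onto C2, or hydrolysis at the C5 methoxy group in place of the C2 one. Fallback: the two ring oxygens are told apart by methylation instead of demethylation, with no strong acid. It sets out from 8, which is converted with DCC and urea–hydrogen peroxide (DMAP cat., CH2Cl2, 0 °C) into bis[(3R)-3-acetoxyhexadecanoyl] peroxide F8. Heating F8 with commercial 2,5-dihydroxy-1,4-benzoquinone in AcOH at 90 °C (thermal radical alkylation of a hydroxyquinone by a diacyl peroxide) should give 3-[(2R)-2-acetoxypentadecyl]-2,5-dihydroxy-1,4-benzoquinone F9, again without a regiochemical choice because the acceptor is symmetric. One equivalent of TMSCHN2 in toluene/MeOH at 0 °C should then methylate the more acidic, unhindered C5 hydroxyl in preference to the C2 hydroxyl beside the side chain, which comes back to the route at 13.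

Step 2. What may go wrong: incomplete facial selectivity in the hydrogenation, or methanolysis of the tert-butyl ester in the warm, slightly acidic medium. Fallback: biocatalytic reduction in place of metal catalysis. Compound 5 is reduced by an (R)-selective ketoreductase (an NADPH-dependent alcohol dehydrogenase chosen from a commercial screening panel) with glucose dehydrogenase and glucose for cofactor recycling, in phosphate buffer (pH 7) with isopropanol or DMSO as co-solvent at 30 °C. It sets out from 5 and comes back to the route at 6; no compound outside the list is made (entry F0).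

**Further compounds**
F1 | step 5 | 2,5-dimethoxybenzene-1,4-diol | COc1cc(O)c(OC)cc1O
F2 | step 5 | 1,2,4,5-tetramethoxybenzene | COc1cc(OC)c(OC)cc1OC
F3 | step 5 | (2,3,5,6-tetramethoxyphenyl)lithium | [Li]c1c(OC)c(OC)cc(OC)c1OC
F4 | step 5 | (2R)-1-chloropentadecan-2-ol | CCCCCCCCCCCCC[C@H](CCl)O
F5 | step 5 | (2R)-2-tridecyloxirane | CCCCCCCCCCCCC[C@@H]1CO1
F6 | step 5 | (2R)-1-(2,3,5,6-tetramethoxyphenyl)pentadecan-2-ol | CCCCCCCCCCCCC[C@H](Cc1c(OC)c(OC)cc(OC)c1OC)O
F7 | step 5 | (2R)-1-(2,3,5,6-tetramethoxyphenyl)pentadecan-2-yl acetate | CCCCCCCCCCCCC[C@H](Cc1c(OC)c(OC)cc(OC)c1OC)OC(C)=O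
F8 | step 6 | bis[(3R)-3-acetoxyhexadecanoyl] peroxide | CCCCCCCCCCCCC[C@H](CC(=O)OOC(=O)C[C@@H](CCCCCCCCCCCCC)OC(C)=O)OC(C)=O
F9 | step 6 | 3-[(2R)-2-acetoxypentadecyl]-2,5-dihydroxy-1,4-benzoquinone | CCCCCCCCCCCCC[C@H](CC1=C(O)C(=O)C=C(O)C1=O)OC(C)=O
F0 | step 2 | none | none
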